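1. In the beta run, at its last reading, 29.7% of the charge was neither solid nor product; in the gamma flask it was 27.1% at 30.0 min and 26.1% at 150 min. So [starting material] looked steady in the gamma flask while solid remained, and I tested your hunch that waiting would carry the gamma flask on its rate.

in all of them: solid substrate 1.1 M
- gamma: free catalyst 10 mol%; temperature 50 °C; the very flask that is asked about, followed so far
- beta: free catalyst 6.7 mol%; temperature 45 °C; run made earlier
- flask: free catalyst 10 mol%; temperature 50 °C; time 4.0 h

- gamma (time / min: product / %, solid substrate / %): 12.0: 29.4, 47.4; 20.0: 34.3, 41.2; 30.0: 37.4, 35.5; 50.0: 41.7, 31.0; 80.0: 47.4, 26.3; 150: 54.2, 19.7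
- beta (time / min: product / %, solid substrate / %): 1.00: 5.6, 72.7; 1.50: 5.6, 69.3; 2.50: 10.5, 62.3; 4.00: 14.0, 60.4; 8.00: 20.5, 56.3; 12.0: 20.9, 49.4

(readings scatter by 1 percentage point)

- north: at 4.0 h raise the temperature by 25 K, then wait 2.0 h
- west: at 4.0 h add free catalyst, 50.0% of the amount charged, then wait 2.0 h
- east: at 4.0 h take out 90% of the product then present, then wait 2.0 h
- north-west: change nothing and wait 2.0 h more

- solid substrate is a solid; its amount is given per volume of the solution
- removed product is counted in
- steps under discussion: solid substrate <-> starting material; starting material + free catalyst -> free catalyst + product; 2 free catalyst -> spent catalyst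
- at the start none of the solid substrate is in solution
- additions bring no volume worth counting

- product, in percent of the solid substrate first charged, at 4.0 h
- what to do for the largest gain in product; "none" if nothing gains more than 2 percentage points (north / west / east / north-west / none)
- product present, with what was taken out counted in, in percent of the solid substrate first charged, after north
- product present, with what was taken out counted in, in percent of the solid substrate first charged, after north-west

2. The gamma flask gained 4.9 percentage points in 8.00 min early and 6.8 points in 70.0 min late, so its late rate was lower than its early rate. But the gain per natural logarithm of time was 9.6 points early and 11 points late. A rate falling as one over time is what second-order deactivation of the free catalyst gives at steady [starting material].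

3. Between the gamma readings at 30.0 min and 150 min I read 10 points. This is the yield per e-fold, the product gained while elapsed time multiplies by e.

4. Carried on from the last reading, it gave me 59.1% at 4.0 h, and 4.2 points more for waiting. The same line implied a lag of 0.834 min. A half dose of free catalyst doubles that lag and restarts the clock, so west offered 45 points, bounded by the 41 points still unconverted. I left heating open, since the beta run changes two settings at once.

The forecast said 58.8% (56.5% to 61%), a little below mine. It chose west, saying “Fresh catalyst restarts the reaction”, with 70% (64% to 78%) after north and 63% (60.5% to 65.5%) after waiting.

5. The flask gave 57.9% at 4.0 h. The best choice was west, gaining 35 points, against 15 points for north, which reached 73.2%, and 4.1 points for waiting, which reached 61.9%.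

    solid substrate ⇌ starting material, rate k1*(cs1 - [starting material]) while solid is left; crystals form when [starting material] > cs1 (solubility = 0.300 M, k = 0.0362 s⁻¹)
    starting material + free catalyst → free catalyst + product (k = 0.216 L mol⁻¹ s⁻¹, Ea = 62.0 kJ mol⁻¹)
    2 free catalyst → spent catalyst (k = 0.293 L mol⁻¹ s⁻¹, Ea = 46.0 kJ mol⁻¹)
    (constants at 50 °C)

6. In this flask [starting material] stood at 27.1% after 24.0 min and 27.3% after 240 min, while free catalyst fell from 1.07% to 0.108% of its charge. Put to ten times the time, the yield per e-fold of 10 points carried this flask to 81.9%. The flask left that long gave 79.9%, with solid substrate at 0%.

Readings and results stem from a simulated flask for an exercise, noise included.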